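The data are calculated for an exercise, noise included.

**The flask.** The easy part first: this closed, stirred flask at constant temperature is charged with substrate, and two earlier runs show how target rises and falls.

| flask | substrate | remark | time |
|---|---|---|---|
| eta | 0.060 M | run made earlier |  |
| delta | 0.090 M | run made earlier |  |
| flask | 0.12 M |  | 10 d |

| run | time / d | target / % |
|---|---|---|
| eta | 0.417 | 6.9 |
| eta | 0.833 | 14.9 |
| eta | 1.67 | 18.9 |
| eta | 3.00 | 15.9 |
| eta | 6.00 | 8.2 |
| delta | 0.417 | 6.6 |
| delta | 0.833 | 13.5 |
| delta | 1.67 | 16.1 |
| delta | 3.00 | 13.6 |
| delta | 6.00 | 6.2 |

(each reading ± 0.3 percentage points)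

- when, up to 10 d, the flask holds most target
- the amount of target, in percent of the substrate charged, at that time
- the first time at which target reaches 10 %, in the same percent, in d

- the numbers in the tables scatter with a standard deviation of 0.3 percentage points

**Charge per target.** At its top reading the eta run holds one target for every 5.29 substrate charged, the delta run one for every 6.21. That count rises by 30.7 L mol⁻¹ of starting concentration; I call this the climb. If a first-order step and a second-order step compete for substrate, the ratio of their rates grows in a straight line with its concentration, so I assume the same climb up to 0.12 M, though two runs are thin support. My reckoning for this flask is one target for every 7.13 substrate, a top of 14.0 %.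

**For you.** The forecast expects 14 % at 1.4 d, and 10 % first reached at 0.68 d: “The peak should fall slightly earlier than in the other runs”. Its top is close to mine, and both come from the same two runs. Do not add substrate: the delta run, with the larger charge, has the lower top reading, 16.1 % against 18.9 %. Do not let the flask wait: the eta run is down to 8.2 % at 6.00 d.

**What came.** The flask tops at 14.7 % at 1.61 d and reaches 10 % at 0.639 d.

    substrate → intermediate (k = 7.60 × 10⁻⁴ min⁻¹)
    intermediate ⇌ target (K = 3.10, k = 0.00130 min⁻¹)
    intermediate ⇌ isomer of the product (K = 9.00, k = 1.80 × 10⁻⁴ min⁻¹)
    2 substrate → self-condensation product (k = 0.00860 L mol⁻¹ min⁻¹)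
    intermediate → decomposed reagent (k = 0.00110 min⁻¹)

**The count again.** The top of this flask is flat: target stands at 14.4 % at 1.29 d and 14.4 % at 2.01 d, and the forecast's 1.4 d lies between these times. This flask's charge per target is 6.80, against my 7.13. For the same flask with 0.048 M of substrate, the climb taken down from the eta run gives 4.92, a top of 20.3 %, and that flask reaches 20.2 %.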